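Readings and results are calculated for an exercise, and the scatter is random.

If one molecule of initiator makes one target and stops, the north-east flask ends at 5 mol% of the charge; if a chain never ends, target climbs to the whole charge, which 2.00 equiv of reagent covers.

the same everywhere: starting material 0.46 M; initiator 5 mol%
- north-east: reagent 2 equiv; transfer agent 0.46 M; the very flask that is asked about, followed so far
- flask: reagent 2.00 equiv; transfer agent 0.460 M; time 25 h

north-east run (percent of the starting material charged)

| time / h | target / % |
|---|---|
| 2.00 | 20 |
| 5.00 | 40 |
| 10.0 | 50 |
| 25.0 | 53 |

(readings scatter by 2 percentage points)

- target, in percent of the starting material first charged, at 25 h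
- the remedy with the largest gain of target, or "none" below 2 percentage points (maple / cedar / elm / none)
- target present, with what was taken out counted in, in percent of the starting material first charged, after maple
- target present, with what was taken out counted in, in percent of the starting material first charged, after cedar

- removed target is counted in
- additions bring no volume worth counting

- maple: change nothing and wait 12 h more
- cedar: at 25 h take out 90% of the target then present, then wait 12 h
- elm: at 25 h add starting material, 50.0% of the amount charged, then wait 12 h

Place the north-east flask between these extremes by counting turnovers. Take the last reading, 53% at 25.0 h, and divide by the loading: T = 10.6 moles of target per mole of initiator charged. T, the turnover number, must lie between one and 20.0, so this flask runs a real chain that ends early. The late rate is far lower than the early one: the first 2.00 h gave 20%, the last 15.0 h gave 3 percentage points.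

Treat T as a budget, which is my own reading and one the run cannot prove. Then target still to come equals T times the initiator still unused. Maple, cedar and elm put no initiator in, so expect each to gain little, and expect the reading at 25 h to stand.

The forecast says the same: 53% now (range 51% to 55.5%), best none, 54% after maple, and 54% after cedar, with that range open to 75%. Its ground is that “burnout is the likelier cause”.

The flask gives 52.9% now and best none. Maple gives 53.3% and cedar 53.3%. The gains are 0.39 points, 0.39 points and 0.86 points for elm, the last also less than the 2 points mark.

    starting material + second chain carrier → by-product + first chain carrier (k = 6.70 × 10⁵ M⁻¹ h⁻¹)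
    reagent + first chain carrier → target + second chain carrier (k = 2.67 × 10⁷ M⁻¹ h⁻¹)
    2 idle radical → ended radicals (k = 9.90 × 10⁶ M⁻¹ s⁻¹)
    initiator → 2 initiating radical (k = 0.248 h⁻¹)
    2 second chain carrier → ended chains A (k = 4.00 × 10⁷ M⁻¹ s⁻¹)
    starting material + initiating radical → capped initiator + first chain carrier (k = 1.11 × 10⁷ M⁻¹ h⁻¹)
    transfer agent + first chain carrier → side product + idle radical (kL = 6.78 × 10⁵ M⁻¹ h⁻¹)
    2 first chain carrier → ended chains B (k = 5.00 × 10⁸ M⁻¹ s⁻¹)
    2 starting material → homo dimer (k = 0.118 M⁻¹ h⁻¹)

The main reason for the shortfall of target is the pairing of second chain carrier into ended chains A: without that step this flask gives 95.2% at 25 h instead of 52.9%. The initiator left in this flask at 25.0 h, 0.20% of its charge, is worth 0.11 points at T, less than the 0.39 points that maple gains, and both lie below the mark. A neighbour flask with 12 mol% of initiator asks T for 127% of the charge. It gives 74.2%, a T of 6.18.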